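The readings were computed from invented constants, noise included.

In a one-step world the south-east run would turn its 0.60 M of partner into as much product, because the two substrates together hold more, 0.800 M.

| flask | left-handed substrate | right-handed substrate | partner | racemization catalyst | remark | time |
|---|---|---|---|---|---|---|
| south-east | 0.40 M | 0.40 M | 0.60 M | 0.80 mM | run made earlier |  |
| south | 0.40 M | 0.40 M | 0.90 M | 0.80 mM | run made earlier |  |
| flask | 0.40 M | 0.40 M | 1.20 M | 0.80 mM |  | 3.0 d |

- south-east (time / d: left-handed product / %, left-handed substrate / %, right-handed product / %): 0.500: 5.5, 42.3, 4.9; 1.04: 6.8, 40.2, 7.5; 1.67: 6.5, 39.6, 6.9; 2.08: 7.9, 40.3, 7.3; 2.50: 8.8, 39.7, 8.8; 3.00: 8.2, 39.8, 7.8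
- south (time / d: left-handed product / %, left-handed substrate / %, right-handed product / %): 0.500: 9.0, 37.7, 6.3; 1.04: 11.1, 36.2, 10.3; 1.67: 11.3, 35.3, 11.5; 2.08: 12.3, 35.1, 11.7; 2.50: 11.1, 35.2, 11.0; 3.00: 11.3, 36.0, 10.2

(each reading ± 0.5 percentage points)

- partner is single-handed; left-handed substrate and right-handed substrate are mirror images of each other, charged as a racemate, each of them at the stated concentration
- reactions considered so far: partner + left-handed substrate -> left-handed product; partner + right-handed substrate -> right-handed product; left-handed substrate + racemization catalyst <-> right-handed substrate + racemization catalyst; racemization catalyst <-> dormant form; left-handed product <-> right-handed product; partner -> decomposed reagent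
- the handed part of partner does not stay in what it makes, so the products of the two hands are mirror images too

- concentration of left-handed product at 3.0 d, in M
- concentration of left-handed substrate at 3.0 d, in M
- concentration of right-handed product at 3.0 d, in M
- concentration of right-handed substrate at 3.0 d, in M
- concentration of partner at 3.0 d, in M

But the last three readings of the south-east run level off at 0.130 M of the two products together, and those of the south run, charged with 0.90 M partner, at 0.180 M. Substrate remains in both, so I take the missing partner as decomposed reagent and read each run as a race. Coupling is pseudo-first-order in partner, with substrate setting its speed, while decomposition is first order, so partner coupled over partner decomposed should go with substrate.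

I divide that quotient by the mean total substrate, taken as the charge less half the product. The readings give 0.377 M⁻¹ for the south-east run and 0.353 M⁻¹ for the south run. I carry their mean, the capture ratio 0.365 M⁻¹, partner coupled per partner decomposed at one molar of substrate.

In the new flask, full substrate gives 0.271 M of product. Putting half of that back as substrate used gives 0.234 M, and going round once more gives 0.239 M. I commit to that total, split evenly, as the south run's two products read 11.1 % and 11.0 % at 2.50 d.

The forecast gives 0.109 M left-handed product, 0.106 M right-handed product, 0.255 M left-handed substrate, 0.33 M right-handed substrate and 0.003 M partner, noting that “the plateau grows with charged partner”. Its product total is lower than mine.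

The flask gives 0.116 M left-handed product, 0.116 M right-handed product, 0.257 M left-handed substrate, 0.310 M right-handed substrate and 0.00147 M partner.

    partner + left-handed substrate → left-handed product (k = 0.0430 M⁻¹ h⁻¹)
    partner + right-handed substrate → right-handed product (k = 0.0140 M⁻¹ h⁻¹)
    left-handed substrate + racemization catalyst ⇌ right-handed substrate + racemization catalyst, rate k3*[racemization catalyst]*[left-handed substrate] forward; the back reaction follows from the equilibrium constant (k = 20.0 M⁻¹ h⁻¹)
    racemization catalyst ⇌ dormant form (K = 2.70, k = 0.0650 h⁻¹)
    left-handed product ⇌ right-handed product (k = 0.140 h⁻¹)
    partner → decomposed reagent (k = 0.0770 h⁻¹)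

The two products in the flask total 0.232 M, against my 0.239 M. At the 0.567 M of substrate standing at 3.0 d, the capture ratio puts the share of partner going to product at 17.1 %, so I reckon the 0.00147 M partner still in the flask worth 2.52 × 10⁻⁴ M more product. For the neighbouring flask, the same charge read at 8.0 d, that reckoning gives 0.232 M of the two products together; it holds 2.17 × 10⁻⁸ M partner, and its products stand at 0.116 M left-handed and 0.116 M right-handed.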